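The readings are calculated with made-up constants, noise included.

**The decision.** I book each flask by what stays held back, not by how fast E falls.

| flask | E | remark | time |
|---|---|---|---|
| epsilon | 0.028 M | run made earlier |  |
| autumn | 0.025 M |  | 8.0 h |
| spring | 0.050 M |  | 8.0 h |
| midnight | 0.10 M |  | 8.0 h |
| dusk | 0.20 M |  | 8.0 h |

- epsilon (time / h: L / %, E / %): 0.667: 8.2, 54.9; 1.33: 15.8, 40.5; 2.00: 19.8, 28.1; 3.00: 30.5, 20.6

(standard deviation of a reading: 1 percentage point)

- [L] at the end for autumn, spring, midnight, dusk, in this order
- how that number moves from the first to the last of them (hardly changes / rises, then falls / falls, then rises / falls all the way / rises all the way)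

- "hardly changes" means that all values lie within two and a half points (for a concentration: within two and a half percent of the largest)

**Held share.** The part of the charge that is neither L nor E, the gap in the mass balance, I call the held share. At 3.00 h in the epsilon run it reads 48.9%, after 52.1% at 2.00 h. Between 0.667 h and 2.00 h E falls by 27 percentage points and L rises by 12 points, so the held share grows there. Between the last two readings the order has turned: the gain of L, 0.107 h⁻¹ of the charge, is larger than the fall of E, 0.0750 h⁻¹. This crossing is a reading, and it carries the scatter.

**The bracket.** My first floor for L at the end is its last epsilon reading, 30.5%, the case where L stays put. E is falling at about 0.405 h⁻¹ in the epsilon run, and at that pace it stands at 2.72% at 8.0 h, which puts my first ceiling for L at 97.3%. If the held share grows no further, the floor tightens to 48.4%. If L keeps its pace from the start, the ceiling tightens to 81.3%.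

**My commitment.** The held share shifts by 3.2 points between its last two readings, so I stay near the floor. With one charge read, I presume the same share at each charge: 0.0121 M, 0.0242 M, 0.0484 M, 0.0968 M.

**The forecast.** It gives 0.017 M, 0.036 M, 0.077 M and 0.16 M, and says the row rises all the way. That is 68.0% to 80.0% of the charge, inside my bracket. Unlike mine, it holds that L “rises slightly faster than proportionally with the charge”.

**The flasks.** They give 0.0126 M, 0.0253 M, 0.0506 M and 0.101 M, and the row rises all the way.

    X ⇌ Q (K = 19.0, k = 0.00980 min⁻¹)
    E ⇌ G (K = 0.360, k = 0.0120 min⁻¹)
    X → L (k = 0.00580 min⁻¹)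
    L → D (k = 3.30 × 10⁻⁶ min⁻¹)
    E ⇌ J (K = 15.0, k = 0.00730 min⁻¹)
    J → X (k = 0.0280 min⁻¹)
    E → L (k = 0.00230 min⁻¹)

**Where it stands.** Autumn ends with 50.6% as L and 2.80% as E, so its held share is 46.6%, of which Q is 40.3%; the epsilon reading at 3.00 h was 48.9%. In dusk, that 48.9% and the 2.80% of E left give 0.0966 M, against 0.101 M. Part of the reason for the level of L in dusk is the step from X to L acting together with the reverse step, G to E: against 0.101 M, the dusk run ends at 0.0465 M without the first and at 0.0482 M without the second.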